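## Structural features

Target 20, (4R)-11-(3,5-dihydroxyphenyl)undecan-4-yl 2,4-dihydroxy-6-undecylbenzoate (C35H54O6), is an open-chain ester of two alkylresorcinol units, each with an unbranched C11 chain, and the two benzene rings are its only rings. Ring A is the acyl part. C1 carries the carboxyl carbon, C2 and C4 carry OH and C6 carries the undecyl chain, so the carbonyl group is flanked on both sides and hydrogen-bonded to the C2 hydroxyl. Ring B is a 5-alkylresorcinol tied through seven CH2 groups (C11′ to C5′) to the only stereocentre, the (R)-carbinol carbon C4′, which also bears the n-propyl end (C3′ to C1′) and the ester oxygen. This stereocentre has no stereogenic neighbour, and its two carbon substituents are unbranched chains that differ only from the fourth atom on, so a reagent that reads size can hardly tell them apart. The fragile groups are the four free phenols (easily oxidised and acylated) and the secondary alkyl salicylate ester, which would not tolerate Lewis-acidic ether cleavage or hot hydroxide. The real difficulty is joining an electron-rich, di-ortho-substituted benzoyl group to a secondary alcohol without loss of configuration at C4′, while also setting the 1,2,4,6-substitution of ring A and telling six oxygen functions apart. The key step exploits the oxygen pattern on alternate carbons (carboxyl carbon, C2, C4, C6): carboxyl carbon, ring A and undecyl chain together are a folded 3,5,7-trioxooctadecanoate (P1 = carboxyl carbon, P2 to P7 = ring carbons C1 to C6, P8 to P18 = undecyl), in which ring bond C1–C6 is the aldol bond P2–P7.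

## Logic of the disconnections

**20 back to 19.** The two phenol O–H bonds of ring B are exchanged for O–CH2Ph bonds. The reason is that the alcohol partner of the key step may offer one O–H only, because ring B phenols would compete for the ketene. Nothing is gained in skeleton, but this is the only protecting-group operation of the plan, since ring A is formed with its phenols free. The forward step must cleave under neutral conditions that leave the non-benzylic secondary ester and C4′ alone.

**19 back to 8 + 15 (through 18, 17 and 16).** The bonds cut are ring bond C1–C6 of ring A (P2–P7) and the acyl C–O bond between P1 and the oxygen on C4′. C2–OH and C4–OH revert to the P3 and P5 ketones. In one sentence: ring A and the ester bond are made together when 16, released by heating 8, is captured by 15 and the resulting chain 17 is folded by aldol closure and dehydration. This sentence does not fit the esterification of a finished benzoic acid. The cut is placed here because the ester forms while P1 is still an unhindered sp carbon, before either ortho substituent exists. A tetrasubstituted arene, its two phenols, their protection and the hindered acylation all disappear at once, leaving a linear masked chain and a simple alcohol. The forward step must capture the ketene intermolecularly and fold the chain P2 to P7 only.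

**8 back to 4 + 6.** The bond cut is P6–P7. P7 is an acyl carbon and P6 is the terminal carbon of a 1,3-dicarbonyl dianion, so the polarity is natural, and the cut separates the purchasable C12 fatty part from the reactive head group. A C21 chain falls into C9 and C12 pieces. The forward step must react at the terminal carbon only and transfer a single acyl group.

**4 back to 1 + 2.** The bond cut is P4–P5. P4 is the γ-carbon of a dienolate and P5 is an acyl carbon. Both pieces are bulk chemicals. The forward step must acylate at the γ-carbon rather than at oxygen or at the α-carbon.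

**6 back to 5.** The bond cut is the amide C–N bond. This only tunes the acyl donor so that one addition takes place in the step that forms 8. The demand on the forward step is trivial.

**15 back to 12 + 13.** The bond cut is the aryl–alkyl bond between ring B and C11′. It lies between a commercial aryl halide that already holds both masked phenols and a chain that ends in an alkene, so no benzylic functional group has to be handled. The forward step needs anti-Markovnikov borylation and an sp3–sp2 coupling that tolerates a free hydroxyl group.

**12 back to 9 + 10.** The bond cut is C5′–C6′, one carbon away from the stereocentre. The C4′–O bond then arrives intact from an enantiopure terminal epoxide, and no catalyst has to distinguish propyl from the long chain. The only demand is attack at the CH2 terminus of the epoxide.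

## Other disconnections considered

**Alternative 1:** This is the first cut that comes to mind, the acyl C–O bond alone. In the forward direction 2,4-bis(benzyloxy)-6-undecylbenzoic acid A1 is activated (acid chloride, mixed anhydride or carbodiimide) and acylates 15 to give the tetrabenzyl ether A2. Alternatively A1 is joined by a Mitsunobu reaction, with inversion, to the (S)-alcohol A3. Fourfold hydrogenolysis follows in either case.
- The carbonyl group of A1 is flanked by an alkoxy group and a long alkyl chain, is twisted out of the ring plane and is fed by two donor oxygens. Acyl transfer to a secondary alcohol should therefore be slow and should call for forcing conditions.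
- The Mitsunobu variant moves the reaction to C4′. There, SN2 displacement at a secondary carbon between two chains competes with elimination and puts the configuration at risk.
- A1 needs a sequence of its own: protection, chain attachment by lateral alkylation or cross-coupling, and saponification of a hindered ester. It also needs two more protecting groups, so the count should exceed that of the chosen plan by several steps.

**Alternative 2:** The cut falls on ring bonds C1–C2 and C5–C6 of ring A. In the forward direction 15 is esterified with an unhindered ynoic acid to the tetradec-2-ynoate A4. A Diels–Alder reaction with 1-methoxy-1,3-bis(trimethylsilyloxy)buta-1,3-diene A5 follows, with loss of the methoxy and silyl groups, to give 19.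
- The regiochemistry is right, since the nucleophilic diene terminus adds to the β-carbon.
- A4 is activated by one ester group only and carries a long alkyl chain on the reacting β-carbon. Prolonged strong heating should be needed, and under such heating A5 is prone to silyl migration and decomposition.
- Ester and ring are made in two separate operations, and both the ynoic acid and A5 must be prepared. This is the nearest rival, but it is longer and rests on a weaker key step.

**Alternative 3:** The cut falls on the bond between ring carbon C1 and the carboxyl carbon. In the forward direction 1,5-bis(benzyloxy)-2-bromo-3-undecylbenzene A6 undergoes palladium-catalysed alkoxycarbonylation with CO and 15 to give A2, followed by hydrogenolysis.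
- Oxidative addition into an electron-rich, di-ortho-substituted bromide is slow.
- Alcoholysis of the hindered acylpalladium species by a secondary alcohol is expected to limit turnover. It is normally driven by a large excess of alcohol, which is not affordable for 15.
- Reductive loss of the halogen is a likely competitor.
- A6 also requires ring A with its chain to be made and protected first, so nothing is saved.

Key step: step 6

Remark: the centre written [C@H] in the given SMILES is read as (R) (O > C5′ chain > propyl > H).

Remark: (R)-2-propyloxirane 10 is taken as a commercial compound of high enantiomeric purity. LiHMDS, LDA and 9-BBN-H are used as commercial solutions.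

## Steps

Step 1
Reactants: 1 2,2,6-trimethyl-4H-1,3-dioxin-4-one; 2 acetyl chloride
Product: 4 2,2-dimethyl-6-(2-oxopropyl)-4H-1,3-dioxin-4-one, via lithium dienolate 3 (not isolated)
Conditions: 1 (2 equiv), LiHMDS (2 equiv), THF, −78 °C; 2 (1 equiv), −78 to −20 °C; 1 M HCl
Reagents that add atoms: lithium hexamethyldisilazide, [Li+].C[Si](C)(C)[N-][Si](C)(C)C (gives the lithium of 3; nothing of it stays in 4)
Why: Kinetic deprotonation of the C6 methyl group gives dienolate 3, which acid chlorides acylate at the γ-carbon (vinylogous Claisen-type C-acylation of a dioxinone) to form P4–P5. The second equivalent of 3 takes up the acidic proton of 4 as it forms and is returned as 1 on the acid quench.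

Step 2
Reactants: 5 dodecanoyl chloride
Product: 6 N-methoxy-N-methyldodecanamide
Conditions: MeNH(OMe)·HCl, Et3N (2.2 equiv), CH2Cl2, 0 °C to rt
Reagents that add atoms: N,O-dimethylhydroxylamine hydrochloride, CNOC.Cl
Why: N-acylation of the hydroxylamine by an unhindered acid chloride (Weinreb amide formation), with no competing reactive site.

Step 3
Reactants: 4 2,2-dimethyl-6-(2-oxopropyl)-4H-1,3-dioxin-4-one; 6 N-methoxy-N-methyldodecanamide
Product: 8 6-(2,4-dioxopentadecyl)-2,2-dimethyl-4H-1,3-dioxin-4-one, via dilithium dianion 7 (not isolated)
Conditions: LDA (2.2 equiv), THF, −78 to −40 °C; 6, −78 to −10 °C; 1 M HCl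
Reagents that add atoms: lithium diisopropylamide, [Li+].CC(C)[N-]C(C)C (gives the lithium of 7; nothing of it stays in 8)
Why: LDA removes first the doubly activated CH2 proton and then a proton of the terminal methyl group, and dianion 7 reacts at the last-formed, most basic terminal carbon (γ-acylation of a 1,3-dicarbonyl dianion, Claisen type) to form P6–P7. The Weinreb amide delivers one acyl group only. Compound 8 is expected as a keto–enol mixture and is used soon after isolation.

Step 4
Reactants: 9 6-bromohex-1-ene; 10 (R)-2-propyloxirane
Product: 12 (R)-undec-10-en-4-ol, via Grignard reagent 11 (not isolated)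
Conditions: 9, Mg, THF, rt; CuI (10 mol %), 10, THF, −30 to 0 °C; 1 M HCl
Reagents that add atoms: magnesium, [Mg] (stands in 11 only; nothing of it stays in 12)
Why: Copper-catalysed SN2 opening of a terminal epoxide by a primary Grignard reagent takes place at the unsubstituted carbon and forms C5′–C6′. The C4′–O bond is not touched, and the CH2 group keeps its rank above propyl, so (R)-10 gives (R)-12. The stereocentre is imported, not created.

Step 5
Reactants: 12 (R)-undec-10-en-4-ol; 13 1,3-bis(benzyloxy)-5-bromobenzene
Product: 15 (R)-11-[3,5-bis(benzyloxy)phenyl]undecan-4-ol, via bis-boryl adduct 14 (not isolated)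
Conditions: 9-BBN-H (2.3 equiv), THF, 0 °C to rt; 13, PdCl2(dppf) (5 mol %), 3 M aq K3PO4, THF/DMF, 60 °C
Reagents that add atoms: 9-borabicyclo[3.3.1]nonane (9-BBN-H), [H]B1C2CCCC1CCC2 (gives the boron groups of 14; only one hydrogen of it stays in 15)
Why: 9-BBN-H adds to the terminal alkene in the anti-Markovnikov sense, and a second equivalent is taken up by the hydroxyl group with loss of H2. Aqueous phosphate frees the hydroxyl group again and activates the alkylborane for transmetallation (B-alkyl Suzuki–Miyaura coupling). The wide-bite-angle ligand favours reductive elimination over β-hydride elimination, and the benzyl ethers and the remote stereocentre are inert.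

Step 6
Reactants: 8 6-(2,4-dioxopentadecyl)-2,2-dimethyl-4H-1,3-dioxin-4-one; 15 (R)-11-[3,5-bis(benzyloxy)phenyl]undecan-4-ol
Product: 19 (R)-11-[3,5-bis(benzyloxy)phenyl]undecan-4-yl 2,4-dihydroxy-6-undecylbenzoate, via acylketene 16 (not isolated), via triketo ester 17 (not isolated), via cyclic aldol 18 (not isolated)
Conditions: 8 (1.3 equiv), 15, PhMe (0.3 M), 110 °C; concentrate; K2CO3, CH2Cl2/i-PrOH, rt; HCl in i-PrOH, rt
Reagents that add atoms: none
Why: At 110 °C the dioxinone ring of 8 undergoes a retro-hetero-Diels–Alder reaction, loses acetone and gives acylketene 16, whose sp carbon P1 has no ortho substituents yet. The O–H of 15 adds to 16 through a planar six-centre (pseudopericyclic) transition state in which the P3 carbonyl oxygen accepts the proton, so the ester C–O bond forms under neutral conditions with little steric demand, and C4′ keeps its (R) configuration because only the O–H bond of 15 breaks. K2CO3 then enolises 17 between P1 and P3, and P2 attacks the P7 ketone in a 6-exo-trig aldol closure (allowed in both the enolendo and the enolexo description of the delocalised β-keto ester enolate) that forms ring bond C1–C6 and gives 18. HCl removes water from 18 and the cyclohexenedione tautomerises to the resorcinol, so aromatic stabilisation pulls the preceding reversible steps through to 19, with both phenols of ring A free. The closest known reaction type is the biomimetic sequence of dioxinone thermolysis, alcohol trapping and aldol aromatisation established for resorcylates and resorcylic acid lactones, which mirrors the P2–P7 folding of a tetraketide. The stereocentres that appear at P2 and P7 in 18 vanish on aromatisation, so no facial control is needed. The step needs chemoselective capture of 16 by the carbinol, which is secured by the benzyl ethers on ring B (15 has a single O–H) and by a high concentration of 15, which lets the bimolecular addition compete with capture by the chain's own enol oxygen. It also needs the aldol closure P2 to P7 in preference to the Claisen closure P6 to P1 and to lactonisation of the P5 enol oxygen onto P1; both of these must expel a secondary alkoxide from a hindered ester, which mild carbonate base does not promote, whereas the aldol path needs no leaving group.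

Step 7
Reactants: 19 (R)-11-[3,5-bis(benzyloxy)phenyl]undecan-4-yl 2,4-dihydroxy-6-undecylbenzoate
Product: 20 (R)-11-(3,5-dihydroxyphenyl)undecan-4-yl 2,4-dihydroxy-6-undecylbenzoate
Conditions: H2 (1 atm), 10 % Pd/C, EtOAc/EtOH, rt
Reagents that add atoms: none
Why: Catalytic hydrogenolysis cleaves the two aryl benzyl ethers under neutral conditions. The ester oxygen sits on a non-benzylic secondary carbon and is not cleaved, so C4′ stays (R).

## Compound list

1 | 2,2,6-trimethyl-4H-1,3-dioxin-4-one | CC1=CC(=O)OC(C)(C)O1 | starting material
2 | acetyl chloride | CC(=O)Cl | starting material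
3 | lithium dienolate of 1 (lithium 2,2-dimethyl-6-methylidene-1,3-dioxin-4-olate) | [Li+].C=C1C=C([O-])OC(C)(C)O1 | intermediate
4 | 2,2-dimethyl-6-(2-oxopropyl)-4H-1,3-dioxin-4-one | CC(=O)CC1=CC(=O)OC(C)(C)O1 | intermediate
5 | dodecanoyl chloride | CCCCCCCCCCCC(=O)Cl | starting material
6 | N-methoxy-N-methyldodecanamide | CCCCCCCCCCCC(=O)N(C)OC | intermediate
7 | dilithium dianion of 4 (bis-enolate with terminal CH2) | [Li+].[Li+].C=C([O-])C=C1C=C([O-])OC(C)(C)O1 | intermediate
8 | 6-(2,4-dioxopentadecyl)-2,2-dimethyl-4H-1,3-dioxin-4-one | CCCCCCCCCCCC(=O)CC(=O)CC1=CC(=O)OC(C)(C)O1 | intermediate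
9 | 6-bromohex-1-ene | C=CCCCCBr | starting material
10 | (R)-2-propyloxirane | CCC[C@@H]1CO1 | starting material
11 | hex-5-en-1-ylmagnesium bromide | C=CCCCC[Mg]Br | intermediate
12 | (R)-undec-10-en-4-ol | O[C@H](CCC)CCCCCC=C | intermediate
13 | 1,3-bis(benzyloxy)-5-bromobenzene | Brc1cc(OCc2ccccc2)cc(OCc2ccccc2)c1 | starting material
14 | (R)-11-(9-borabicyclo[3.3.1]nonan-9-yl)undecan-4-yl 9-borabicyclo[3.3.1]nonane-9-borinate | C1CC2CCCC(C1)B2O[C@H](CCC)CCCCCCCB1C2CCCC1CCC2 | intermediate
15 | (R)-11-[3,5-bis(benzyloxy)phenyl]undecan-4-ol | O[C@H](CCC)CCCCCCCc1cc(OCc2ccccc2)cc(OCc2ccccc2)c1 | intermediate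
16 | octadec-1-ene-1,3,5,7-tetraone (acylketene) | CCCCCCCCCCCC(=O)CC(=O)CC(=O)C=C=O | intermediate
17 | (R)-11-[3,5-bis(benzyloxy)phenyl]undecan-4-yl 3,5,7-trioxooctadecanoate | CCCCCCCCCCCC(=O)CC(=O)CC(=O)CC(=O)O[C@H](CCC)CCCCCCCc1cc(OCc2ccccc2)cc(OCc2ccccc2)c1 | intermediate
18 | (R)-11-[3,5-bis(benzyloxy)phenyl]undecan-4-yl 2-hydroxy-4,6-dioxo-2-undecylcyclohexane-1-carboxylate (ring centres undefined, transient) | CCCCCCCCCCCC1(O)CC(=O)CC(=O)C1C(=O)O[C@H](CCC)CCCCCCCc1cc(OCc2ccccc2)cc(OCc2ccccc2)c1 | intermediate
19 | (R)-11-[3,5-bis(benzyloxy)phenyl]undecan-4-yl 2,4-dihydroxy-6-undecylbenzoate | CCCCCCCCCCCc1cc(O)cc(O)c1C(=O)O[C@H](CCC)CCCCCCCc1cc(OCc2ccccc2)cc(OCc2ccccc2)c1 | intermediate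
20 | (R)-11-(3,5-dihydroxyphenyl)undecan-4-yl 2,4-dihydroxy-6-undecylbenzoate | CCCCCCCCCCCc1cc(O)cc(O)c1C(=O)O[C@H](CCC)CCCCCCCc1cc(O)cc(O)c1 | target

## Step count and least certain steps

Total step count: 7. Longest linear sequence: 4 steps (1, 3, 6, 7 or 4, 5, 6, 7).

**Step 6 (key step).** The ketene may be consumed before the hindered secondary hydroxyl group reaches it, either by its own chain (attack of an enol oxygen on the ketene carbon) or by self-addition, because the internal path is unimolecular. In the second stage, ring closure with loss of the alkoxy group may compete with the aldol closure if the medium becomes too basic.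

The fallback sets out from 8 and 15 and returns at 20. It reverses the order of events, making the ring first and the ester second. Compound 8 is aromatised with its mask in place (Et3N, CH2Cl2, rt; the same P2–P7 aldol closure, now from the dioxinone C5 carbon) to 7-hydroxy-2,2-dimethyl-5-undecyl-4H-1,3-benzodioxin-4-one F1. The phenol is benzylated (BnBr, K2CO3, DMF) to 7-(benzyloxy)-2,2-dimethyl-5-undecyl-4H-1,3-benzodioxin-4-one F2. Compound 15 is deprotonated with NaHMDS in THF and opens the activated cyclic acyl acetal of F2, with loss of the mask, to give (R)-11-[3,5-bis(benzyloxy)phenyl]undecan-4-yl 4-(benzyloxy)-2-hydroxy-6-undecylbenzoate F3. Hydrogenolysis under the conditions of step 7 removes the three benzyl groups and gives 20.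

**Step 3.** Proton transfer to the strongly basic dianion, from the α-CH2 group of 6 or from the product as it forms, may outrun C–C bond formation, so that conversion stalls. Acylation at oxygen is the second risk.

The fallback sets out from 4 and returns at 8. Dianion 7 is added at −78 °C to commercial dodecanal, a far better electrophile, in an aldol addition. This gives 6-(4-hydroxy-2-oxopentadecyl)-2,2-dimethyl-4H-1,3-dioxin-4-one F4, which is racemic at a centre that is removed at once. F4 is oxidised with Dess–Martin periodinane to 8.

**Step 1.** Acylation at oxygen or at the α-carbon may compete with γ-acylation. A second acylation may also occur, because the product is more acidic than 1.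

The fallback sets out from 1 and returns at 4. Dienolate 3 is trapped with TMSCl as 2,2-dimethyl-6-methylidene-4-(trimethylsilyloxy)-1,3-dioxine F5. A vinylogous Mukaiyama aldol addition to acetaldehyde (BF3·OEt2, CH2Cl2, −78 °C) gives 6-(2-hydroxypropyl)-2,2-dimethyl-4H-1,3-dioxin-4-one F6. Dess–Martin oxidation of F6 gives 4.

**Step 5.** Consumption of the borane at the hydroxyl group may leave hydroboration incomplete. Slow transmetallation may also open the way to β-hydride elimination with alkene isomerisation, or to protodeboronation.

The fallback sets out from 12 and returns at 20. The aryl–chain junction is moved by one bond and made by olefin metathesis. Wittig methylenation of commercial 3,5-bis(benzyloxy)benzaldehyde gives 1,3-bis(benzyloxy)-5-vinylbenzene F7. Cross-metathesis of F7 with 12 (second-generation ruthenium carbene, CH2Cl2, 40 °C), which tolerates the free hydroxyl group, gives (R,E)-11-[3,5-bis(benzyloxy)phenyl]undec-10-en-4-ol F8. F8 takes the place of 15 in step 6 and gives (R,E)-11-[3,5-bis(benzyloxy)phenyl]undec-10-en-4-yl 2,4-dihydroxy-6-undecylbenzoate F9. The conditions of step 7 saturate the alkene and cleave both benzyl ethers in the same operation to give 20.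

## Further compounds

F1 | step 6 | 7-hydroxy-2,2-dimethyl-5-undecyl-4H-1,3-benzodioxin-4-one | CCCCCCCCCCCc1cc(O)cc2OC(C)(C)OC(=O)c12
F2 | step 6 | 7-(benzyloxy)-2,2-dimethyl-5-undecyl-4H-1,3-benzodioxin-4-one | CCCCCCCCCCCc1cc(OCc3ccccc3)cc2OC(C)(C)OC(=O)c12
F3 | step 6 | (R)-11-[3,5-bis(benzyloxy)phenyl]undecan-4-yl 4-(benzyloxy)-2-hydroxy-6-undecylbenzoate | CCCCCCCCCCCc1cc(OCc2ccccc2)cc(O)c1C(=O)O[C@H](CCC)CCCCCCCc1cc(OCc2ccccc2)cc(OCc2ccccc2)c1
F4 | step 3 | 6-(4-hydroxy-2-oxopentadecyl)-2,2-dimethyl-4H-1,3-dioxin-4-one (racemic) | CCCCCCCCCCCC(O)CC(=O)CC1=CC(=O)OC(C)(C)O1
F5 | step 1 | 2,2-dimethyl-6-methylidene-4-(trimethylsilyloxy)-1,3-dioxine | C=C1C=C(O[Si](C)(C)C)OC(C)(C)O1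
F6 | step 1 | 6-(2-hydroxypropyl)-2,2-dimethyl-4H-1,3-dioxin-4-one (racemic) | CC(O)CC1=CC(=O)OC(C)(C)O1
F7 | step 5 | 1,3-bis(benzyloxy)-5-vinylbenzene | C=Cc1cc(OCc2ccccc2)cc(OCc2ccccc2)c1
F8 | step 5 | (R,E)-11-[3,5-bis(benzyloxy)phenyl]undec-10-en-4-ol | O[C@H](CCC)CCCCC/C=C/c1cc(OCc2ccccc2)cc(OCc2ccccc2)c1
F9 | step 5 | (R,E)-11-[3,5-bis(benzyloxy)phenyl]undec-10-en-4-yl 2,4-dihydroxy-6-undecylbenzoate | CCCCCCCCCCCc1cc(O)cc(O)c1C(=O)O[C@H](CCC)CCCCC/C=C/c1cc(OCc2ccccc2)cc(OCc2ccccc2)c1
A1 | alternative 1 | 2,4-bis(benzyloxy)-6-undecylbenzoic acid | CCCCCCCCCCCc1cc(OCc2ccccc2)cc(OCc2ccccc2)c1C(=O)O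
A2 | alternative 1 | (R)-11-[3,5-bis(benzyloxy)phenyl]undecan-4-yl 2,4-bis(benzyloxy)-6-undecylbenzoate | CCCCCCCCCCCc1cc(OCc2ccccc2)cc(OCc2ccccc2)c1C(=O)O[C@H](CCC)CCCCCCCc1cc(OCc2ccccc2)cc(OCc2ccccc2)c1
A3 | alternative 1 | (S)-11-[3,5-bis(benzyloxy)phenyl]undecan-4-ol | O[C@@H](CCC)CCCCCCCc1cc(OCc2ccccc2)cc(OCc2ccccc2)c1
A4 | alternative 2 | (R)-11-[3,5-bis(benzyloxy)phenyl]undecan-4-yl tetradec-2-ynoate | CCCCCCCCCCCC#CC(=O)O[C@H](CCC)CCCCCCCc1cc(OCc2ccccc2)cc(OCc2ccccc2)c1
A5 | alternative 2 | 1-methoxy-1,3-bis(trimethylsilyloxy)buta-1,3-diene | COC(O[Si](C)(C)C)=CC(=C)O[Si](C)(C)C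
A6 | alternative 3 | 1,5-bis(benzyloxy)-2-bromo-3-undecylbenzene | CCCCCCCCCCCc1cc(OCc2ccccc2)cc(OCc2ccccc2)c1Br
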